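**Plan**

- Retrosynthesis: each dihydrobenzofuran is cut at its C2–C3 bond (carbene C–H insertion into a 4-methoxybenzyl ether). This leads back to a dibenzosuberone whose ring A carries an aroyl group and two phenols.
- Ring A, the central benzene, is then cut at two C–C bonds: the bond between the aroyl-bearing carbon and the oxygenated carbon beside it, and the bond between the two ring-A carbons that carry the benzylic carbons of the seven-membered ring.
- Feature used: ring A is a resorcinol whose only C–H lies between the two oxygens and whose other three carbons carry contiguous carbon substituents. It therefore maps onto a 1,1-dimethoxy-3-silyloxybutadiene and an alkynyl ketone joined through ring B (the resorcinol ring of the seven-membered ring).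
- Forward: ring B is extended to a cinnamate, arylated, converted to the alkyne, formylated, joined to 4,4-dimethoxybut-3-en-2-one by an aldol reaction and acylated to the ynone. Silylation gives the diene, one thermal step closes ring A and the seven-membered ring together, one double C–H insertion closes both dihydrofurans, and global demethylation follows.
- Stereochemistry: the diarylmethine centre comes from a rhodium/(S)-BINAP conjugate addition. C-3 of both dihydrofurans comes from the chiral dirhodium catalyst, reinforced at the seven-membered-ring carbon by the neighbouring aryl group. C-2 of both comes from acid-mediated equilibration of the cis to the trans ring in the last step.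

Key step: step 9

Assumption: the sense of induction is taken from the models for simple substrates ((S)-BINAP–Rh–aryl adds to the α-si face of an (E)-enoate; Rh2(R-PTAD)4 is written for the antipode that gives 3R at each new dihydrofuran carbon); if either is reversed on these substrates, the mirror-image ligand or catalyst is used.

Remark: the carbon between rings A and B is carried through the cycloaddition at the alcohol oxidation level (as a silyl ether, both epimers). Compounds 13–20 are therefore epimer mixtures at that carbon; the mixture converges in step 10.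

**Route**

Step 1
Reactants: 1 1-bromo-3,5-dimethoxybenzene
Product: 2 2-bromo-4,6-dimethoxybenzaldehyde
Conditions: POCl3, DMF, 0 → 90 °C; then H2O
Reagents that add atoms: N,N-dimethylformamide CN(C)C=O; water O
Why: Vilsmeier–Haack formylation of the electron-rich arene takes place para to one methoxy group and ortho to the other, next to bromine, the position between the two methoxy groups being more hindered.

Step 2
Reactants: 2 2-bromo-4,6-dimethoxybenzaldehyde; 3 triethyl phosphonoacetate
Product: 4 ethyl (2E)-3-(2-bromo-4,6-dimethoxyphenyl)prop-2-enoate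
Conditions: NaH, THF, 0 °C → rt
Reagents that add atoms: none
Why: Horner–Wadsworth–Emmons olefination of a non-enolisable aryl aldehyde with a stabilised phosphonate anion gives the (E)-cinnamate.

Step 3
Reactants: 4 ethyl (2E)-3-(2-bromo-4,6-dimethoxyphenyl)prop-2-enoate; 5 2,4-dimethoxyphenylboronic acid
Product: 6 ethyl (3R)-3-(2-bromo-4,6-dimethoxyphenyl)-3-(2,4-dimethoxyphenyl)propanoate
Conditions: [Rh(OH)((S)-BINAP)]2 (3 mol %), 5 (3 equiv), dioxane/H2O 10:1, 50 °C
Reagents that add atoms: none
Why: Hayashi–Miyaura asymmetric 1,4-addition: the aryl–rhodium–BINAP species inserts the (E)-enoate on its α-si face under control of (S)-BINAP and protonolysis of the oxa-π-allyl gives the 3R ester, the aryl bromide being inert to the rhodium catalyst.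

Step 4
Reactants: 6 ethyl (3R)-3-(2-bromo-4,6-dimethoxyphenyl)-3-(2,4-dimethoxyphenyl)propanoate
Product: 8 1-bromo-2-[(1R)-1-(2,4-dimethoxyphenyl)but-3-yn-1-yl]-3,5-dimethoxybenzene, via aldehyde 7 (not isolated)
Conditions: i-Bu2AlH (1.1 equiv), CH2Cl2, −78 °C; then MeOH, K2CO3, dimethyl (1-diazo-2-oxopropyl)phosphonate, −78 °C → rt
Reagents that add atoms: dimethyl (1-diazo-2-oxopropyl)phosphonate COP(=O)(OC)C(=[N+]=[N-])C(C)=O
Why: Partial reduction stops at the aluminium hemiacetal, methanolysis releases the aldehyde, and the Ohira–Bestmann variant of the Seyferth–Gilbert homologation converts it to the terminal alkyne without touching the β-stereocentre.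

Step 5
Reactants: 8 1-bromo-2-[(1R)-1-(2,4-dimethoxyphenyl)but-3-yn-1-yl]-3,5-dimethoxybenzene
Product: 10 2-[(1R)-1-(2,4-dimethoxyphenyl)but-3-yn-1-yl]-3,5-dimethoxybenzaldehyde, via dilithio species 9 (not isolated)
Conditions: n-BuLi (2.1 equiv), THF, −78 °C; DMF (1.1 equiv), −78 °C; then aq. NH4Cl
Reagents that add atoms: N,N-dimethylformamide CN(C)C=O
Why: Deprotonation of the alkyne and bromine–lithium exchange give a dianion whose aryllithium reacts with DMF at −78 °C far faster than the lithium acetylide (Bouveault-type formylation), so the ring alone is formylated and the acetylide is reprotonated on quench.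

Step 6
Reactants: 10 2-[(1R)-1-(2,4-dimethoxyphenyl)but-3-yn-1-yl]-3,5-dimethoxybenzaldehyde; 11 4,4-dimethoxybut-3-en-2-one
Product: 14 5-(tert-butyldimethylsilyloxy)-5-{2-[(1R)-1-(2,4-dimethoxyphenyl)but-3-yn-1-yl]-3,5-dimethoxyphenyl}-1,1-dimethoxypent-1-en-3-one (both C-5 epimers), via lithium dienolate 12 (not isolated), via lithium aldolate 13 (not isolated)
Conditions: LiN(i-Pr)2 (1.05 equiv), 11, THF, −78 °C; 10, −78 °C; then t-BuMe2SiOTf (1.1 equiv), −78 → −40 °C
Reagents that add atoms: tert-butyldimethylsilyl trifluoromethanesulfonate CC(C)(C)[Si](C)(C)OS(=O)(=O)C(F)(F)F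
Why: Kinetic deprotonation of the methyl group of the vinylogous carbonate gives the cross-conjugated dienolate, whose aldol addition to the non-enolisable aldehyde is trapped in situ as the silyl ether so that retro-aldol reaction and cyclisation of the alkoxide onto the ketene acetal are avoided; the carbinol centre is formed without control and is removed in step 10.

Step 7
Reactants: 14 silyl ether of the aldol adduct; 15 3,5-dimethoxybenzoyl chloride
Product: 16 5-(tert-butyldimethylsilyloxy)-5-{2-[(1R)-1-(2,4-dimethoxyphenyl)-5-(3,5-dimethoxyphenyl)-5-oxopent-3-yn-1-yl]-3,5-dimethoxyphenyl}-1,1-dimethoxypent-1-en-3-one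
Conditions: PdCl2(PPh3)2 (2 mol %), CuI (4 mol %), Et3N, THF, rt
Reagents that add atoms: none
Why: Acyl Sonogashira coupling (copper acetylide onto an aroylpalladium chloride) gives the ynone under mild amine conditions that leave the β-silyloxy enone and the ketene acetal untouched.

Step 8
Reactants: 16 ynone
Product: 17 (5R)-5-{2-[(2Z)-1-(tert-butyldimethylsilyloxy)-5,5-dimethoxy-3-(trimethylsilyloxy)penta-2,4-dien-1-yl]-4,6-dimethoxyphenyl}-5-(2,4-dimethoxyphenyl)-1-(3,5-dimethoxyphenyl)pent-2-yn-1-one
Conditions: Me3SiOTf, Et3N, Et2O, −20 → 0 °C; pentane, filtration, evaporation; used crude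
Reagents that add atoms: trimethylsilyl trifluoromethanesulfonate C[Si](C)(C)OS(=O)(=O)C(F)(F)F
Why: Soft enolisation (silyl triflate/amine) of the only enolisable ketone gives the 2-silyloxydiene with the (Z)-enol ether geometry usual for this method, which puts the ring-B-bearing carbon on the outer side of the s-cis diene, and no free enolate is formed that could attack the ynone.

Step 9
Reactants: 17 silyloxydiene ynone
Product: 20 (10R)-1-(3,5-dimethoxybenzoyl)-10-(2,4-dimethoxyphenyl)-2,7,9-trimethoxy-10,11-dihydro-5H-dibenzo[a,d][7]annulene-4,5-diol (both C-5 epimers), via ketal cycloadduct 18 (not isolated), via bis-silyl arene 19 (not isolated)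
Conditions: toluene (5 mM), 2,6-di-tert-butyl-4-methylphenol (cat.), 110 °C; then Bu4NF, AcOH, THF, 0 °C
Reagents that add atoms: none
Why: Proposed new method: a normal-electron-demand [4+2] cycloaddition joins the 1,1-dimethoxy-3-silyloxydiene to the tethered ynone, the diene carbon remote from the acetal (the most nucleophilic terminus) bonding to the ynone β-carbon and the acetal carbon to the α-carbon, and the ketal cyclohexadiene 18 then loses methanol by 1,4-elimination to give the arene; the closest known reaction type is the intermolecular Diels–Alder reaction of 1,1-dialkoxy-3-silyloxybutadienes with alkynyl ketones or quinones, which gives resorcinol monoethers after loss of alcohol. Ring A closes by the cycloaddition itself, both new C–C bonds being ring-A bonds. The seven-membered ring closes as the tether ring in the fused mode, its five-atom tether held by the ortho-phenylene of ring B and biased by the silyloxy-substituted sp3 carbon. No stereocentre that survives is created: the sp3 ring carbon of 18 is aromatised, the silyloxy carbon is an epimer mixture erased in step 10, and the aryl-bearing centre set in step 3 is a spectator. The step needs regiocontrol only, secured twice, by the tether and by the matched polarisation of diene and ynone, while the (Z)-enol ether keeps the tether outside the s-cis diene and high dilution suppresses intermolecular addition. Fluoride then removes both silyl groups, so that the product has a phenol beside the carbinol and a methoxy group beside the aroyl ketone, the two ring-A oxygens differentiated.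

Step 10
Reactants: 20 dibenzosuberane diol
Product: 21 (10R)-1-(3,5-dimethoxybenzoyl)-10-(2,4-dimethoxyphenyl)-4-hydroxy-2,7,9-trimethoxy-10,11-dihydro-5H-dibenzo[a,d][7]annulen-5-one
Conditions: MnO2 (activated, excess), CH2Cl2, rt, dark
Reagents that add atoms: none
Why: Activated MnO2 oxidises the doubly benzylic alcohol to the diaryl ketone and leaves the acyl-deactivated phenol alone, so both carbinol epimers converge; light is excluded because the ketone is ortho to the diarylmethine and could photoenolise.

Step 11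
Reactants: 21 hydroxy diketone
Product: 22 (10R)-1-(3,5-dimethoxybenzoyl)-10-(2,4-dimethoxyphenyl)-2,4-dihydroxy-7,9-dimethoxy-10,11-dihydro-5H-dibenzo[a,d][7]annulen-5-one
Conditions: BCl3 (3 equiv), CH2Cl2, −78 → 0 °C; then H2O
Reagents that add atoms: none
Why: Chelation-controlled demethylation: BCl3 bound between a ketone and an ortho methoxy group cleaves only that ether, here the ring-A methoxy beside the aroyl group, while the six methoxy groups that are not ortho to a carbonyl stay.

Step 12
Reactants: 22 dihydroxy diketone; 23 4-methoxybenzyl chloride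
Product: 24 (10R)-1-(3,5-dimethoxybenzoyl)-10-(2,4-dimethoxyphenyl)-7,9-dimethoxy-2,4-bis[(4-methoxybenzyl)oxy]-10,11-dihydro-5H-dibenzo[a,d][7]annulen-5-one
Conditions: 23 (2.5 equiv), K2CO3, DMF, 60 °C
Reagents that add atoms: none
Why: Williamson etherification of the two ortho-acyl phenols installs on each ring-A oxygen the benzylic CH2 that becomes C-2 of a dihydrofuran together with its 4-methoxyphenyl group.

Step 13
Reactants: 24 bis(4-methoxybenzyl) ether
Product: 25 bis-hydrazone of 24
Conditions: N2H4·H2O (excess), AcOH (cat.), n-BuOH, 110 °C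
Reagents that add atoms: hydrazine NN
Why: Acid-catalysed condensation of hydrazine with both diaryl ketones gives the hydrazones (as E/Z mixtures, which is of no consequence), forcing conditions being chosen for the ortho-substituted carbonyls.

Step 14
Reactants: 25 bis-hydrazone
Product: 27 octa-O-methyl ether of the target epimeric at C-2 of both dihydrobenzofurans (both rings cis-2S,3R), via bis(diazo) compound 26 (not isolated)
Conditions: MnO2, CH2Cl2, 0 °C, filtration; then Rh2(R-PTAD)4 (2 mol %), CH2Cl2, 0 °C → rt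
Reagents that add atoms: none
Why: Oxidation gives the two diaryldiazomethanes, whose donor/donor rhodium carbenes insert into the neighbouring ArO–CH2Ar C–H bond (1,5-insertion, known for carbenes from 2-benzyloxybenzophenone hydrazones) to give cis-2,3-diaryl-2,3-dihydrobenzofurans; the chiral carboxylate ligands fix C-3 of each ring as R, and at the carbene inside the seven-membered ring the pseudoaxial 2,4-dimethoxyphenyl group directs the incoming CH2 to the opposite face, which is the same sense.

Step 15
Reactants: 27 cis,cis-bis(dihydrobenzofuran) octamethyl ether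
Product: 29 CNP0154047.1, via trans-trans octamethyl ether 28 (not isolated)
Conditions: BBr3 (excess), CH2Cl2, −78 °C → rt; then H2O
Reagents that add atoms: none
Why: BBr3 first ionises each benzylic C2–O bond reversibly to a 4-oxybenzyl cation that recloses to the more stable trans ring (inversion at C-2 only, C-3 untouched), and then cleaves the eight aryl methyl ethers by bromide dealkylation.

**Compound list**

1 | 1-bromo-3,5-dimethoxybenzene | COc1cc(Br)cc(OC)c1 | starting material
2 | 2-bromo-4,6-dimethoxybenzaldehyde | COc1cc(OC)c(C=O)c(Br)c1 | intermediate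
3 | triethyl phosphonoacetate | CCOC(=O)CP(=O)(OCC)OCC | starting material
4 | ethyl (2E)-3-(2-bromo-4,6-dimethoxyphenyl)prop-2-enoate | CCOC(=O)/C=C/c1c(Br)cc(OC)cc1OC | intermediate
5 | 2,4-dimethoxyphenylboronic acid | COc1ccc(B(O)O)c(OC)c1 | starting material
6 | ethyl (3R)-3-(2-bromo-4,6-dimethoxyphenyl)-3-(2,4-dimethoxyphenyl)propanoate | CCOC(=O)C[C@H](c1ccc(OC)cc1OC)c1c(Br)cc(OC)cc1OC | intermediate
7 | (3R)-3-(2-bromo-4,6-dimethoxyphenyl)-3-(2,4-dimethoxyphenyl)propanal (not isolated) | O=CC[C@H](c1ccc(OC)cc1OC)c1c(Br)cc(OC)cc1OC | intermediate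
8 | 1-bromo-2-[(1R)-1-(2,4-dimethoxyphenyl)but-3-yn-1-yl]-3,5-dimethoxybenzene | C#CC[C@H](c1ccc(OC)cc1OC)c1c(Br)cc(OC)cc1OC | intermediate
9 | dilithio species from 8: aryllithium at the former C–Br carbon and lithium acetylide (not isolated) | [Li]C#CC[C@H](c1ccc(OC)cc1OC)c1c([Li])cc(OC)cc1OC | intermediate
10 | 2-[(1R)-1-(2,4-dimethoxyphenyl)but-3-yn-1-yl]-3,5-dimethoxybenzaldehyde | O=Cc1cc(OC)cc(OC)c1[C@H](CC#C)c1ccc(OC)cc1OC | intermediate
11 | 4,4-dimethoxybut-3-en-2-one | COC(OC)=CC(C)=O | starting material
12 | lithium 4,4-dimethoxybuta-1,3-dien-2-olate (not isolated) | [Li]OC(=C)C=C(OC)OC | intermediate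
13 | lithium aldolate: lithium alkoxide of 5-{2-[(1R)-1-(2,4-dimethoxyphenyl)but-3-yn-1-yl]-3,5-dimethoxyphenyl}-5-hydroxy-1,1-dimethoxypent-1-en-3-one, both C-5 epimers (not isolated) | COC(OC)=CC(=O)CC(O[Li])c1cc(OC)cc(OC)c1[C@H](CC#C)c1ccc(OC)cc1OC | intermediate
14 | 5-(tert-butyldimethylsilyloxy)-5-{2-[(1R)-1-(2,4-dimethoxyphenyl)but-3-yn-1-yl]-3,5-dimethoxyphenyl}-1,1-dimethoxypent-1-en-3-one, both C-5 epimers | COC(OC)=CC(=O)CC(O[Si](C)(C)C(C)(C)C)c1cc(OC)cc(OC)c1[C@H](CC#C)c1ccc(OC)cc1OC | intermediate
15 | 3,5-dimethoxybenzoyl chloride | COc1cc(cc(OC)c1)C(Cl)=O | starting material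
16 | 5-(tert-butyldimethylsilyloxy)-5-{2-[(1R)-1-(2,4-dimethoxyphenyl)-5-(3,5-dimethoxyphenyl)-5-oxopent-3-yn-1-yl]-3,5-dimethoxyphenyl}-1,1-dimethoxypent-1-en-3-one, both C-5 epimers | COC(OC)=CC(=O)CC(O[Si](C)(C)C(C)(C)C)c1cc(OC)cc(OC)c1[C@H](CC#CC(=O)c1cc(OC)cc(OC)c1)c1ccc(OC)cc1OC | intermediate
17 | (5R)-5-{2-[(2Z)-1-(tert-butyldimethylsilyloxy)-5,5-dimethoxy-3-(trimethylsilyloxy)penta-2,4-dien-1-yl]-4,6-dimethoxyphenyl}-5-(2,4-dimethoxyphenyl)-1-(3,5-dimethoxyphenyl)pent-2-yn-1-one, both epimers at the silyloxy carbon | COC(OC)=C/C(O[Si](C)(C)C)=C/C(O[Si](C)(C)C(C)(C)C)c1cc(OC)cc(OC)c1[C@H](CC#CC(=O)c1cc(OC)cc(OC)c1)c1ccc(OC)cc1OC | intermediate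
18 | ketal cycloadduct: cyclohexa-1,4-diene with the C(OMe)2 carbon beside the aroyl-bearing alkene carbon, fused to the new seven-membered ring, epimer mixture at the two unassigned sp3 carbons (not isolated) | COC1(OC)C=C(O[Si](C)(C)C)C2C(O[Si](C)(C)C(C)(C)C)c3cc(OC)cc(OC)c3[C@@H](c3ccc(OC)cc3OC)CC2=C1C(=O)c1cc(OC)cc(OC)c1 | intermediate
19 | bis-silyl arene: 4-O-trimethylsilyl-5-O-tert-butyldimethylsilyl derivative of 20 (not isolated) | COc1cc(O[Si](C)(C)C)c2c(c1C(=O)c1cc(OC)cc(OC)c1)C[C@H](c1ccc(OC)cc1OC)c1c(OC)cc(OC)cc1C2O[Si](C)(C)C(C)(C)C | intermediate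
20 | (10R)-1-(3,5-dimethoxybenzoyl)-10-(2,4-dimethoxyphenyl)-2,7,9-trimethoxy-10,11-dihydro-5H-dibenzo[a,d][7]annulene-4,5-diol, both C-5 epimers | COc1cc(O)c2c(c1C(=O)c1cc(OC)cc(OC)c1)C[C@H](c1ccc(OC)cc1OC)c1c(OC)cc(OC)cc1C2O | intermediate
21 | (10R)-1-(3,5-dimethoxybenzoyl)-10-(2,4-dimethoxyphenyl)-4-hydroxy-2,7,9-trimethoxy-10,11-dihydro-5H-dibenzo[a,d][7]annulen-5-one | COc1cc(O)c2c(c1C(=O)c1cc(OC)cc(OC)c1)C[C@H](c1ccc(OC)cc1OC)c1c(OC)cc(OC)cc1C2=O | intermediate
22 | (10R)-1-(3,5-dimethoxybenzoyl)-10-(2,4-dimethoxyphenyl)-2,4-dihydroxy-7,9-dimethoxy-10,11-dihydro-5H-dibenzo[a,d][7]annulen-5-one | Oc1cc(O)c2c(c1C(=O)c1cc(OC)cc(OC)c1)C[C@H](c1ccc(OC)cc1OC)c1c(OC)cc(OC)cc1C2=O | intermediate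
23 | 4-methoxybenzyl chloride | COc1ccc(CCl)cc1 | starting material
24 | (10R)-1-(3,5-dimethoxybenzoyl)-10-(2,4-dimethoxyphenyl)-7,9-dimethoxy-2,4-bis[(4-methoxybenzyl)oxy]-10,11-dihydro-5H-dibenzo[a,d][7]annulen-5-one | COc1ccc(COc2cc(OCc3ccc(OC)cc3)c3c(c2C(=O)c2cc(OC)cc(OC)c2)C[C@H](c2ccc(OC)cc2OC)c2c(OC)cc(OC)cc2C3=O)cc1 | intermediate
25 | bis-hydrazone of 24 (C=N–NH2 at the ring ketone and at the aroyl ketone, E/Z mixture) | COc1ccc(COc2cc(OCc3ccc(OC)cc3)c3c(c2C(=NN)c2cc(OC)cc(OC)c2)C[C@H](c2ccc(OC)cc2OC)c2c(OC)cc(OC)cc2C3=NN)cc1 | intermediate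
26 | bis(diazo) compound from 25 (not isolated) | COc1ccc(COc2cc(OCc3ccc(OC)cc3)c3c(c2C(=[N+]=[N-])c2cc(OC)cc(OC)c2)C[C@H](c2ccc(OC)cc2OC)c2c(OC)cc(OC)cc2C3=[N+]=[N-])cc1 | intermediate
27 | octa-O-methyl ether of the target with both dihydrobenzofurans cis (2S,3R in each ring; R at the diarylmethine of the seven-membered ring) | COc1ccc([C@H]2Oc3cc4c5c(c3[C@H]2c2cc(OC)cc(OC)c2)C[C@H](c2ccc(OC)cc2OC)c2c(OC)cc(OC)cc2[C@H]5[C@@H](c2ccc(OC)cc2)O4)cc1 | intermediate
28 | octa-O-methyl ether of the target, both dihydrobenzofurans trans (2R,3R) (not isolated) | COc1ccc([C@@H]2Oc3cc4c5c(c3[C@H]2c2cc(OC)cc(OC)c2)C[C@H](c2ccc(OC)cc2OC)c2c(OC)cc(OC)cc2[C@H]5[C@H](c2ccc(OC)cc2)O4)cc1 | intermediate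
29 | CNP0154047.1: octaphenol, both dihydrobenzofurans trans-(2R,3R), R at the CH(2,4-dihydroxyphenyl) of the seven-membered ring | Oc1ccc([C@@H]2Oc3cc4c5c(c3[C@H]2c2cc(O)cc(O)c2)C[C@H](c2ccc(O)cc2O)c2c(O)cc(O)cc2[C@H]5[C@H](c2ccc(O)cc2)O4)cc1 | target

**Step count**

Total steps: 15. Longest linear sequence: 15 steps, from 1.

**Steps most likely to fail**

Step 9 (proposed new method). The diene may be consumed by desilylation or by hydrolysis of the ketene acetal faster than the seven-membered ring can close, or the closure may be too slow entropically. The fallback builds ring A by the known intermolecular reaction and closes the seven-membered ring afterwards. It sets out from aldehyde 10: acyl Sonogashira coupling with 15 (conditions of step 7) gives the ynone aldehyde F1. Heating F1 with commercially available 1,1-dimethoxy-3-(trimethylsilyloxy)buta-1,3-diene (toluene, 80 °C) gives the ketal cycloadduct F2 with the same regiochemistry. On dilute acid work-up F2 loses methanol and the silyl group to give the 2-aroyl-3-methoxy-5-hydroxyphenyl compound F3, whose ring-A position between the phenol and the tether-bearing carbon is still C–H. Deprotonation of the phenol with EtMgBr and heating in toluene then bring about ortho-selective hydroxyalkylation of the magnesium phenoxide by the tethered aldehyde (Casiraghi type). Only the seven-membered ring can form, and the sequence comes back to the route at diol 20.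

Step 14. The two carbenes may react along other paths: azine formation, insertion into the tertiary diarylmethine C–H next to ring B, or insertion of the seven-membered-ring carbene on the wrong face if substrate and catalyst are mismatched. The fallback sets out from diol 20 and uses the carbon between rings A and B as an ortho-quinone methide. With (4-methoxybenzyl)dimethylsulfonium tetrafluoroborate and Cs2CO3 (CH2Cl2, 40 °C) the o-hydroxybenzhydrol loses water, the sulfonium ylide adds to the methide carbon on the face away from the 2,4-dimethoxyphenyl group, and the phenoxide displaces dimethyl sulfide; this known [4+1] annulation gives the trans-dihydrobenzofuran ketone F4. The aroyl ketone of F4 is then taken alone through the operations of steps 11 to 14, an insertion of the simple benzophenone type: BCl3 gives phenol F5, 4-methoxybenzyl chloride the ether F6, hydrazine the hydrazone F7, MnO2 the diazo compound F8, and Rh2(R-PTAD)4 the cis-dihydrobenzofuran F9. Under the conditions of step 15, F9 epimerises at its one cis ring and so comes back to the route at 28, which is demethylated to 29.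

Step 3. Carbometalation of the doubly ortho-substituted cinnamate may be slow while the electron-rich boronic acid is lost by protodeboronation, giving low conversion or eroded enantioselectivity. The fallback is an auxiliary-controlled cuprate addition and sets out from ester 4. Saponification (LiOH, THF/H2O) gives the acid F10, pivaloyl chloride/Et3N the mixed anhydride F11, and the lithium salt of (S)-4-phenyl-1,3-oxazolidin-2-one the imide F12. 2,4-Dimethoxyphenylmagnesium bromide with CuBr·SMe2 (THF, −40 °C) adds to the chelated s-cis enoyl imide on the face away from the phenyl group to give the adduct F13 with the 3R configuration. EtOMgBr in EtOH/THF then releases the auxiliary, and the sequence comes back to the route at ester 6.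

**Further compounds**

F1 | step 9 | 2-[(1R)-1-(2,4-dimethoxyphenyl)-5-(3,5-dimethoxyphenyl)-5-oxopent-3-yn-1-yl]-3,5-dimethoxybenzaldehyde | O=Cc1cc(OC)cc(OC)c1[C@H](CC#CC(=O)c1cc(OC)cc(OC)c1)c1ccc(OC)cc1OC
F2 | step 9 | ketal cycloadduct of F1 with 1,1-dimethoxy-3-(trimethylsilyloxy)buta-1,3-diene (not isolated) | COC1(OC)C=C(O[Si](C)(C)C)CC(C[C@H](c2ccc(OC)cc2OC)c2c(OC)cc(OC)cc2C=O)=C1C(=O)c1cc(OC)cc(OC)c1
F3 | step 9 | 2-[(1R)-2-[2-(3,5-dimethoxybenzoyl)-5-hydroxy-3-methoxyphenyl]-1-(2,4-dimethoxyphenyl)ethyl]-3,5-dimethoxybenzaldehyde | COc1cc(O)cc(C[C@H](c2ccc(OC)cc2OC)c2c(OC)cc(OC)cc2C=O)c1C(=O)c1cc(OC)cc(OC)c1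
F4 | step 14 | aroyl ketone carrying the trans-dihydrobenzofuran fused to the seven-membered ring (ring-A methoxy beside the ketone) | COc1cc2c3c(c1C(=O)c1cc(OC)cc(OC)c1)C[C@H](c1ccc(OC)cc1OC)c1c(OC)cc(OC)cc1[C@H]3[C@H](c1ccc(OC)cc1)O2
F5 | step 14 | phenol from F4 (ring-A hydroxyl beside the ketone) | Oc1cc2c3c(c1C(=O)c1cc(OC)cc(OC)c1)C[C@H](c1ccc(OC)cc1OC)c1c(OC)cc(OC)cc1[C@H]3[C@H](c1ccc(OC)cc1)O2
F6 | step 14 | 4-methoxybenzyl ether of F5 | COc1ccc(COc2cc3c4c(c2C(=O)c2cc(OC)cc(OC)c2)C[C@H](c2ccc(OC)cc2OC)c2c(OC)cc(OC)cc2[C@H]4[C@H](c2ccc(OC)cc2)O3)cc1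
F7 | step 14 | hydrazone of F6 | COc1ccc(COc2cc3c4c(c2C(=NN)c2cc(OC)cc(OC)c2)C[C@H](c2ccc(OC)cc2OC)c2c(OC)cc(OC)cc2[C@H]4[C@H](c2ccc(OC)cc2)O3)cc1
F8 | step 14 | diazo compound from F7 (not isolated) | COc1ccc(COc2cc3c4c(c2C(=[N+]=[N-])c2cc(OC)cc(OC)c2)C[C@H](c2ccc(OC)cc2OC)c2c(OC)cc(OC)cc2[C@H]4[C@H](c2ccc(OC)cc2)O3)cc1
F9 | step 14 | octa-O-methyl ether with the 3,5-dimethoxyphenyl-bearing dihydrobenzofuran cis (2S,3R) and the other trans (2R,3R) | COc1ccc([C@H]2Oc3cc4c5c(c3[C@H]2c2cc(OC)cc(OC)c2)C[C@H](c2ccc(OC)cc2OC)c2c(OC)cc(OC)cc2[C@H]5[C@H](c2ccc(OC)cc2)O4)cc1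
F10 | step 3 | (2E)-3-(2-bromo-4,6-dimethoxyphenyl)prop-2-enoic acid | OC(=O)/C=C/c1c(Br)cc(OC)cc1OC
F11 | step 3 | mixed anhydride of F10 with pivalic acid (not isolated) | CC(C)(C)C(=O)OC(=O)/C=C/c1c(Br)cc(OC)cc1OC
F12 | step 3 | (4S)-3-[(2E)-3-(2-bromo-4,6-dimethoxyphenyl)prop-2-enoyl]-4-phenyl-1,3-oxazolidin-2-one | O=C(/C=C/c1c(Br)cc(OC)cc1OC)N1[C@@H](c2ccccc2)COC1=O
F13 | step 3 | (4S)-3-[(3R)-3-(2-bromo-4,6-dimethoxyphenyl)-3-(2,4-dimethoxyphenyl)propanoyl]-4-phenyl-1,3-oxazolidin-2-one | O=C(C[C@H](c1ccc(OC)cc1OC)c1c(Br)cc(OC)cc1OC)N1[C@@H](c2ccccc2)COC1=O
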